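**Retrosynthetic overview**
- Last C–C bond: the linker CH2–C(sp2) bond to the tetrasubstituted cyclohexene carbon, made by B-alkyl Suzuki–Miyaura coupling of the 9-BBN adduct of a vinyl perhydrobenzoxepine with a cyclohexenyl triflate; global desilylation follows.
- Cyclohexene fragment (ring present from the start): cyclohexane-1,3-dione → C-methylation, C-allylation, CBS desymmetrisation, α-methylation, enol triflate, cross-metathesis with 2-methylbut-3-en-2-ol.
- Oxepane fragment, carbocycle first: phenol → quinone monoketal → Rh/BINAP conjugate vinylation → two α′-alkylations (quaternary methyl/homoprenyl carbon) → conjugate reduction, deketalisation, MeCeCl2 addition.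
- Oxepane ring closed last on that cyclohexanone: Shi epoxidation, then a new silyl triflate/silane reductive 7-endo keto-epoxide oxacyclisation that sets the trans ring fusion.
- Ring order: cyclohexane (from phenol) → oxepane → union with the preformed cyclohexene.

Assumption: the catalyst antipodes named ((S)-BINAP, (S)-Me-CBS, D-fructose-derived Shi ketone) are those the usual models predict for the configurations drawn; the other antipode is used if the sense is reversed on these substrates.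

**Cyclohexene fragment**

Step 1
Reactants: 1 cyclohexane-1,3-dione
Product: 2 2-methylcyclohexane-1,3-dione
Conditions: MeI, KOH, H2O/dioxane, reflux
Reagents that add atoms: iodomethane CI
Why: C-alkylation of the stabilised 1,3-dione enolate (classical dione methylation); no stereocentre is formed.

Step 2
Reactants: 2 2-methylcyclohexane-1,3-dione; 3 allyl bromide
Product: 4 2-allyl-2-methylcyclohexane-1,3-dione
Conditions: 1 M NaOH (aq), Bu4NI (cat.), rt
Reagents that add atoms: none
Why: second enolate C-alkylation with the reactive allylic halide gives the prochiral quaternary carbon.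

Step 3
Reactants: 4 2-allyl-2-methylcyclohexane-1,3-dione
Product: 5 (2R,3R)-2-allyl-3-hydroxy-2-methylcyclohexan-1-one (OH cis to allyl)
Conditions: (S)-Me-CBS oxazaborolidine (15 mol %), catecholborane (1.1 equiv), toluene, −60 °C; MeOH, aq. NaOH work-up
Reagents that add atoms: none
Why: Corey–Bakshi–Shibata reduction desymmetrises the prochiral dione; the catalyst gives the 3R carbinol (quaternary carbon as the large group) and the matched carbonyl is the one attacked anti to allyl, so OH ends cis to allyl and C2 becomes R.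

Step 4
Reactants: 5 (2R,3R)-2-allyl-3-hydroxy-2-methylcyclohexan-1-one
Product: 6 (2R,3R)-2-allyl-3-[(tert-butyldimethylsilyl)oxy]-2-methylcyclohexan-1-one
Conditions: TBSOTf, 2,6-lutidine, CH2Cl2, −78 → 0 °C
Reagents that add atoms: tert-butyldimethylsilyl trifluoromethanesulfonate CC(C)(C)[Si](C)(C)OS(=O)(=O)C(F)(F)F
Why: silyl ether formation on the hindered secondary alcohol; stereocentres are untouched.

Step 5
Reactants: 6 (2R,3R)-2-allyl-3-[(tert-butyldimethylsilyl)oxy]-2-methylcyclohexan-1-one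
Product: 8 (2R,3R,6RS)-2-allyl-3-[(tert-butyldimethylsilyl)oxy]-2,6-dimethylcyclohexan-1-one, via lithium enolate 7 (not isolated)
Conditions: LDA, THF, −78 °C; MeI, −78 → 0 °C
Reagents that add atoms: iodomethane CI
Why: kinetic enolate alkylation at C6, the only enolisable position; the new C6 centre becomes sp2 in step 6, so its configuration is irrelevant.

Step 6
Reactants: 8 (2R,3R,6RS)-2-allyl-3-[(tert-butyldimethylsilyl)oxy]-2,6-dimethylcyclohexan-1-one
Product: 10 (5R,6R)-6-allyl-5-[(tert-butyldimethylsilyl)oxy]-2,6-dimethylcyclohex-1-en-1-yl trifluoromethanesulfonate, via potassium enolate 9 (not isolated)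
Conditions: KHMDS, THF, −78 °C; PhNTf2, −78 → 0 °C
Reagents that add atoms: N-phenylbis(trifluoromethanesulfonimide) O=S(=O)(N(c1ccccc1)S(=O)(=O)C(F)(F)F)C(F)(F)F
Why: O-triflation of the tetrasubstituted enolate (enol triflate formation) fixes the ring double bond between C1 and the methyl-bearing carbon.

Step 7
Reactants: 10 (5R,6R)-6-allyl-5-[(tert-butyldimethylsilyl)oxy]-2,6-dimethylcyclohex-1-en-1-yl trifluoromethanesulfonate; 11 2-methylbut-3-en-2-ol
Product: 12 (5R,6R)-5-[(tert-butyldimethylsilyl)oxy]-6-[(2E)-4-hydroxy-4-methylpent-2-en-1-yl]-2,6-dimethylcyclohex-1-en-1-yl trifluoromethanesulfonate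
Conditions: second-generation Hoveyda–Grubbs catalyst RuCl2(H2IMes)(=CH-C6H4-2-OiPr) (5 mol %), 11 (4 equiv), CH2Cl2, 40 °C
Reagents that add atoms: none
Why: olefin cross-metathesis of the terminal allyl group with the hindered tertiary allylic alcohol gives the E-disubstituted alkene under thermodynamic control; triflate, silyl ether and the tetrasubstituted alkene are inert.

**Oxepane fragment**

Step 8
Reactants: 13 phenol
Product: 14 4,4-dimethoxycyclohexa-2,5-dien-1-one
Conditions: PhI(OAc)2 (2.2 equiv), MeOH, 0 °C → rt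
Reagents that add atoms: methanol CO
Why: hypervalent-iodine oxidative dearomatisation (para-methoxylation, then ketalisation) gives the quinone monoketal.

Step 9
Reactants: 14 4,4-dimethoxycyclohexa-2,5-dien-1-one; 15 potassium vinyltrifluoroborate
Product: 16 (5S)-5-ethenyl-4,4-dimethoxycyclohex-2-en-1-one
Conditions: [Rh(cod)2]BF4 (3 mol %), (S)-BINAP (3.3 mol %), Et3N, toluene/H2O 20:1, 25 °C; 15 (1.05 equiv)
Reagents that add atoms: none
Why: Hayashi–Miyaura rhodium-catalysed asymmetric 1,4-addition of an alkenyltrifluoroborate to one of the two equivalent enone arms; (S)-BINAP directs the vinyl group to the face that gives the 5S centre.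

Step 10
Reactants: 16 (5S)-5-ethenyl-4,4-dimethoxycyclohex-2-en-1-one
Product: 18 (5R,6R)-5-ethenyl-4,4-dimethoxy-6-methylcyclohex-2-en-1-one (methyl trans to vinyl), via lithium dienolate 17 (not isolated)
Conditions: LDA, THF, −78 °C; MeI, −78 → −40 °C
Reagents that add atoms: iodomethane CI
Why: kinetic α′-enolate alkylation (the other α-carbon is vinylic and the γ-carbon is the ketal carbon), methyl entering trans to vinyl; this centre is planarised again in step 11.

Step 11
Reactants: 18 (5R,6R)-5-ethenyl-4,4-dimethoxy-6-methylcyclohex-2-en-1-one; 19 5-iodo-2-methylpent-2-ene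
Product: 21 (5R,6R)-5-ethenyl-4,4-dimethoxy-6-methyl-6-(4-methylpent-3-en-1-yl)cyclohex-2-en-1-one, via lithium dienolate 20 (not isolated)
Conditions: LDA, THF, −78 → −40 °C; HMPA, 19 (2 equiv), −40 → 0 °C
Reagents that add atoms: none
Why: α′-alkylation of the cross-conjugated lithium dienolate with a primary iodide (Stork–Danheiser-type quaternisation); the electrophile approaches anti to the neighbouring pseudoaxial vinyl group, so homoprenyl ends trans and methyl cis to vinyl.

Step 12
Reactants: 21 (5R,6R)-5-ethenyl-4,4-dimethoxy-6-methyl-6-(4-methylpent-3-en-1-yl)cyclohex-2-en-1-one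
Product: 22 (2R,3R)-3-ethenyl-4,4-dimethoxy-2-methyl-2-(4-methylpent-3-en-1-yl)cyclohexan-1-one
Conditions: [(Ph3P)CuH]6 (0.4 equiv), H2O (2 equiv), THF, rt
Reagents that add atoms: none
Why: copper hydride conjugate reduction (Stryker reagent) is selective for the enone C=C over the vinyl and trisubstituted alkenes; stereocentres are untouched.

Step 13
Reactants: 22 (2R,3R)-3-ethenyl-4,4-dimethoxy-2-methyl-2-(4-methylpent-3-en-1-yl)cyclohexan-1-one
Product: 23 (2R,3R)-3-ethenyl-2-methyl-2-(4-methylpent-3-en-1-yl)cyclohexane-1,4-dione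
Conditions: 10% aq. oxalic acid on SiO2, CH2Cl2, rt
Reagents that add atoms: water O
Why: mild acetal hydrolysis on wet silica; the dimethyl ketal cleaves quickly, before the α-vinyl ketone can enolise and epimerise.

Step 14
Reactants: 23 (2R,3R)-3-ethenyl-2-methyl-2-(4-methylpent-3-en-1-yl)cyclohexane-1,4-dione
Product: 24 (2R,3R,4S)-3-ethenyl-4-hydroxy-2,4-dimethyl-2-(4-methylpent-3-en-1-yl)cyclohexan-1-one
Conditions: MeLi (1.3 equiv), CeCl3 (1.5 equiv), THF, −78 °C
Reagents that add atoms: methyllithium [Li]C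
Why: non-basic organocerium 1,2-addition goes to the less hindered C4 ketone (C1 is neopentylic), from the face anti to the adjacent vinyl group and to the 1,3-related pseudoaxial ring methyl, giving the 4S alcohol with OH cis to both.

Step 15
Reactants: 24 (2R,3R,4S)-3-ethenyl-4-hydroxy-2,4-dimethyl-2-(4-methylpent-3-en-1-yl)cyclohexan-1-one
Product: 25 (2R,3R,4S)-2-{2-[(2R)-3,3-dimethyloxiran-2-yl]ethyl}-3-ethenyl-4-hydroxy-2,4-dimethylcyclohexan-1-one
Conditions: D-fructose-derived Shi ketone (30 mol %), Oxone, K2CO3, Bu4NHSO4, MeCN/CH2(OMe)2/aq. Na2B4O7 buffer (pH 10.5), 0 °C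
Reagents that add atoms: potassium peroxymonosulfate [K+].[O-]S(=O)(=O)OO
Why: Shi asymmetric epoxidation; the electron-rich trisubstituted alkene reacts far faster than the vinyl group and the chiral dioxirane sets the (R)-epoxide by reagent control.

Step 16
Reactants: 25 (2R,3R,4S)-2-{2-[(2R)-3,3-dimethyloxiran-2-yl]ethyl}-3-ethenyl-4-hydroxy-2,4-dimethylcyclohexan-1-one
Product: 28 (3R,5aR,6R,7S,9aR)-6-ethenyl-2,2,5a,7-tetramethyl-3,7-bis[(triethylsilyl)oxy]decahydro-1-benzoxepine, via keto epoxide triethylsilyl ether 26 (not isolated), via oxocarbenium triflate 27 (not isolated)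
Conditions: TESOTf (2.5 equiv), 2,6-di-tert-butyl-4-methylpyridine (3 equiv), Et3SiH (5 equiv), CH2Cl2, −78 → −30 °C
Reagents that add atoms: triethylsilyl trifluoromethanesulfonate CC[Si](CC)(CC)OS(=O)(=O)C(F)(F)F
Why: Proposed new method: silyl-triflate-triggered reductive 7-endo oxacyclisation of a 5,6-epoxy ketone — after silylation of the tertiary alcohol, the silyl cation activates the trisubstituted epoxide, the weakly nucleophilic ketone oxygen attacks its tertiary (most cation-stabilised) carbon, and Et3SiH intercepts the seven-membered oxocarbenium ion (a bicyclic ketal formed reversibly is reopened by the bulky silyl group only at the less hindered secondary oxygen, back to the same cation); hydride enters axially, anti to the angular methyl, setting the trans ring fusion (9aR) while the epoxide CH carbon keeps its R configuration; the closest known reaction types are Lewis-acid endo-selective epoxide openings terminated by a carbonyl oxygen, acid-catalysed keto-epoxide bicycloketalisation and silane reductive etherification of ketones.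

**Fragment union and end game**

Step 17
Reactants: 28 (3R,5aR,6R,7S,9aR)-6-ethenyl-2,2,5a,7-tetramethyl-3,7-bis[(triethylsilyl)oxy]decahydro-1-benzoxepine; 12 (5R,6R)-5-[(tert-butyldimethylsilyl)oxy]-6-[(2E)-4-hydroxy-4-methylpent-2-en-1-yl]-2,6-dimethylcyclohex-1-en-1-yl trifluoromethanesulfonate
Product: 30 tris-silyl ether of the target (TES on the oxepane and tertiary cyclohexane oxygens; TBS on the cyclohexene oxygen), via alkylborane 29 (not isolated)
Conditions: 28 (1.3 equiv), 9-BBN dimer, THF, 60 °C; then aq. Cs2CO3, 12, Pd(dppf)Cl2 (10 mol %), AsPh3 (10 mol %), DMF/THF/H2O, 50 °C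
Reagents that add atoms: none
Why: anti-Markovnikov hydroboration of the terminal vinyl group followed by B-alkyl Suzuki–Miyaura coupling (oxidative addition of zerovalent palladium into the enol triflate, base-assisted alkyl transfer from boron, reductive elimination) forms the linker-to-cyclohexene bond without touching any stereocentre.

Step 18
Reactants: 30 tris-silyl ether of the target
Product: 31 target
Conditions: TBAF (6 equiv), THF, 50 °C
Reagents that add atoms: none
Why: fluoride desilylation removes the TBS and both TES groups; the basic, non-acidic conditions spare the tertiary allylic alcohol and the tetrasubstituted alkene.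

**Compound list**

1 | cyclohexane-1,3-dione | O=C1CCCC(=O)C1 | starting material
2 | 2-methylcyclohexane-1,3-dione | CC1C(=O)CCCC1=O | intermediate
3 | allyl bromide | C=CCBr | starting material
4 | 2-allyl-2-methylcyclohexane-1,3-dione | C=CCC1(C)C(=O)CCCC1=O | intermediate
5 | (2R,3R)-2-allyl-3-hydroxy-2-methylcyclohexan-1-one | O=C1[C@](C)(CC=C)[C@H](O)CCC1 | intermediate
6 | (2R,3R)-2-allyl-3-[(tert-butyldimethylsilyl)oxy]-2-methylcyclohexan-1-one | O=C1[C@](C)(CC=C)[C@H](O[Si](C)(C)C(C)(C)C)CCC1 | intermediate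
7 | lithium enolate of 6 (C1–C6 enolate) | [Li+].[O-]C=1[C@](C)(CC=C)[C@H](O[Si](C)(C)C(C)(C)C)CCC=1 | intermediate
8 | (2R,3R,6RS)-2-allyl-3-[(tert-butyldimethylsilyl)oxy]-2,6-dimethylcyclohexan-1-one | O=C1[C@](C)(CC=C)[C@H](O[Si](C)(C)C(C)(C)C)CCC1C | intermediate
9 | potassium enolate of 8 | [K+].[O-]C=1[C@](C)(CC=C)[C@H](O[Si](C)(C)C(C)(C)C)CCC=1C | intermediate
10 | (5R,6R)-6-allyl-5-[(tert-butyldimethylsilyl)oxy]-2,6-dimethylcyclohex-1-en-1-yl trifluoromethanesulfonate | CC1=C(OS(=O)(=O)C(F)(F)F)[C@](C)(CC=C)[C@H](O[Si](C)(C)C(C)(C)C)CC1 | intermediate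
11 | 2-methylbut-3-en-2-ol | CC(C)(O)C=C | starting material
12 | (5R,6R)-5-[(tert-butyldimethylsilyl)oxy]-6-[(2E)-4-hydroxy-4-methylpent-2-en-1-yl]-2,6-dimethylcyclohex-1-en-1-yl trifluoromethanesulfonate | CC1=C(OS(=O)(=O)C(F)(F)F)[C@](C)(C/C=C/C(C)(C)O)[C@H](O[Si](C)(C)C(C)(C)C)CC1 | intermediate
13 | phenol | Oc1ccccc1 | starting material
14 | 4,4-dimethoxycyclohexa-2,5-dien-1-one | COC1(OC)C=CC(=O)C=C1 | intermediate
15 | potassium vinyltrifluoroborate | [K+].C=C[B-](F)(F)F | starting material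
16 | (5S)-5-ethenyl-4,4-dimethoxycyclohex-2-en-1-one | O=C1C=CC(OC)(OC)[C@H](C=C)C1 | intermediate
17 | lithium dienolate of 16 | [Li+].[O-]C=1C=CC(OC)(OC)[C@H](C=C)C=1 | intermediate
18 | (5R,6R)-5-ethenyl-4,4-dimethoxy-6-methylcyclohex-2-en-1-one | O=C1C=CC(OC)(OC)[C@H](C=C)[C@H]1C | intermediate
19 | 5-iodo-2-methylpent-2-ene | CC(C)=CCCI | starting material
20 | lithium dienolate of 18 | [Li+].[O-]C=1C=CC(OC)(OC)[C@H](C=C)C=1C | intermediate
21 | (5R,6R)-5-ethenyl-4,4-dimethoxy-6-methyl-6-(4-methylpent-3-en-1-yl)cyclohex-2-en-1-one | O=C1C=CC(OC)(OC)[C@H](C=C)[C@@]1(C)CCC=C(C)C | intermediate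
22 | (2R,3R)-3-ethenyl-4,4-dimethoxy-2-methyl-2-(4-methylpent-3-en-1-yl)cyclohexan-1-one | O=C1CCC(OC)(OC)[C@H](C=C)[C@@]1(C)CCC=C(C)C | intermediate
23 | (2R,3R)-3-ethenyl-2-methyl-2-(4-methylpent-3-en-1-yl)cyclohexane-1,4-dione | O=C1CCC(=O)[C@H](C=C)[C@@]1(C)CCC=C(C)C | intermediate
24 | (2R,3R,4S)-3-ethenyl-4-hydroxy-2,4-dimethyl-2-(4-methylpent-3-en-1-yl)cyclohexan-1-one | O=C1CC[C@](C)(O)[C@H](C=C)[C@@]1(C)CCC=C(C)C | intermediate
25 | (2R,3R,4S)-2-{2-[(2R)-3,3-dimethyloxiran-2-yl]ethyl}-3-ethenyl-4-hydroxy-2,4-dimethylcyclohexan-1-one | O=C1CC[C@](C)(O)[C@H](C=C)[C@@]1(C)CC[C@H]2OC2(C)C | intermediate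
26 | tertiary triethylsilyl ether of 25 | O=C1CC[C@](C)(O[Si](CC)(CC)CC)[C@H](C=C)[C@@]1(C)CC[C@H]2OC2(C)C | intermediate
27 | oxepanyl oxocarbenium triflate (ring O+=C9a; C3–OTES, C7–OTES) | C=C[C@@H]1[C@@]2(C)CC[C@@H](O[Si](CC)(CC)CC)C(C)(C)[O+]=C2CC[C@]1(C)O[Si](CC)(CC)CC.[O-]S(=O)(=O)C(F)(F)F | intermediate
28 | (3R,5aR,6R,7S,9aR)-6-ethenyl-2,2,5a,7-tetramethyl-3,7-bis[(triethylsilyl)oxy]decahydro-1-benzoxepine | C=C[C@@H]1[C@@]2(C)CC[C@@H](O[Si](CC)(CC)CC)C(C)(C)O[C@@H]2CC[C@]1(C)O[Si](CC)(CC)CC | intermediate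
29 | B-alkyl-9-borabicyclo[3.3.1]nonane from 28 (boron on the terminal linker carbon) | C1CCC2CCCC1B2CC[C@@H]1[C@@]2(C)CC[C@@H](O[Si](CC)(CC)CC)C(C)(C)O[C@@H]2CC[C@]1(C)O[Si](CC)(CC)CC | intermediate
30 | tris-silyl ether of the target (3,7-bis-TES on the benzoxepine; TBS on the cyclohexenol) | CC1=C(CC[C@@H]2[C@@]3(C)CC[C@@H](O[Si](CC)(CC)CC)C(C)(C)O[C@@H]3CC[C@]2(C)O[Si](CC)(CC)CC)[C@](C)(C/C=C/C(C)(C)O)[C@H](O[Si](C)(C)C(C)(C)C)CC1 | intermediate
31 | target | CC1=C(CC[C@@H]2[C@@]3(C)CC[C@@H](O)C(C)(C)O[C@@H]3CC[C@]2(C)O)[C@](C)(C/C=C/C(C)(C)O)[C@H](O)CC1 | target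

**Totals**
Total step count: 18. Longest linear sequence: 11 steps (steps 8–18, from phenol); the other branch is 9 steps (steps 1–7, 17, 18).

**Three steps most likely to fail**

Step 16 (the proposed new step). The risks are 6-exo attack, hydride shift of the activated epoxide, or funnelling through the bicyclic ketal to the tetrahydropyran. The fallback uses known chemistry and sets out from 25. NaBH4 in MeOH at 0 °C reduces the ketone by axial attack to the equatorial alcohol (1S,2R,3R,4R)-3-{2-[(2R)-3,3-dimethyloxiran-2-yl]ethyl}-2-ethenyl-1,3-dimethylcyclohexane-1,4-diol F1. Catalytic camphorsulfonic acid in CH2Cl2 at −20 °C then effects the acid-catalysed hydroxy-epoxide cyclisation; the 7-endo product (3R,5aR,6R,7S,9aR)-6-ethenyl-2,2,5a,7-tetramethyldecahydro-1-benzoxepine-3,7-diol F2 is separated from the 6-exo tetrahydropyran isomer. TESOTf/2,6-lutidine silylates both hydroxyls and the route is rejoined at 28.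

Step 17. Both partners are hindered: a neopentylic alkylborane and a tetrasubstituted triflate next to a quaternary carbon. The fallback sets out from 28 and replaces boron by zinc. Hydroboration with 9-BBN and NaOH/H2O2 oxidation give 2-[(3R,5aR,6R,7S,9aR)-2,2,5a,7-tetramethyl-3,7-bis(triethylsilyloxy)decahydro-1-benzoxepin-6-yl]ethan-1-ol F3. I2/PPh3/imidazole gives the (3R,5aR,6R,7S,9aR)-6-(2-iodoethyl) bis-TES ether F4, and zinc dust/LiCl in THF gives the corresponding alkylzinc iodide F5. Base-free Negishi coupling of F5 with 12 (Pd(OAc)2/SPhos, THF/NMP, 40 °C; the free tertiary alcohol is tolerated) rejoins the route at 30.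

Step 14. A single methyl addition must distinguish two ketones and one face. The fallback sets out from 22 and masks the C1 carbonyl as its alcohol. NaBH4 gives (1R,2R,3R)-3-ethenyl-4,4-dimethoxy-2-methyl-2-(4-methylpent-3-en-1-yl)cyclohexan-1-ol F6. Oxalic acid on wet silica gives (2R,3R,4R)-2-ethenyl-4-hydroxy-3-methyl-3-(4-methylpent-3-en-1-yl)cyclohexan-1-one F7. MeLi/CeCl3 (2.5 equiv) gives (1S,2R,3R,4R)-2-ethenyl-1,3-dimethyl-3-(4-methylpent-3-en-1-yl)cyclohexane-1,4-diol F8. Dess–Martin periodinane oxidises only the secondary alcohol and the route is rejoined at 24.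

**Further compounds**

F1 | step 16 | (1S,2R,3R,4R)-3-{2-[(2R)-3,3-dimethyloxiran-2-yl]ethyl}-2-ethenyl-1,3-dimethylcyclohexane-1,4-diol | O[C@@H]1CC[C@](C)(O)[C@H](C=C)[C@@]1(C)CC[C@H]2OC2(C)C
F2 | step 16 | (3R,5aR,6R,7S,9aR)-6-ethenyl-2,2,5a,7-tetramethyldecahydro-1-benzoxepine-3,7-diol | C=C[C@@H]1[C@@]2(C)CC[C@@H](O)C(C)(C)O[C@@H]2CC[C@]1(C)O
F3 | step 17 | 2-[(3R,5aR,6R,7S,9aR)-2,2,5a,7-tetramethyl-3,7-bis(triethylsilyloxy)decahydro-1-benzoxepin-6-yl]ethan-1-ol | OCC[C@@H]1[C@@]2(C)CC[C@@H](O[Si](CC)(CC)CC)C(C)(C)O[C@@H]2CC[C@]1(C)O[Si](CC)(CC)CC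
F4 | step 17 | (3R,5aR,6R,7S,9aR)-6-(2-iodoethyl)-2,2,5a,7-tetramethyl-3,7-bis(triethylsilyloxy)decahydro-1-benzoxepine | ICC[C@@H]1[C@@]2(C)CC[C@@H](O[Si](CC)(CC)CC)C(C)(C)O[C@@H]2CC[C@]1(C)O[Si](CC)(CC)CC
F5 | step 17 | alkylzinc iodide from F4 (zinc on the terminal linker carbon) | I[Zn]CC[C@@H]1[C@@]2(C)CC[C@@H](O[Si](CC)(CC)CC)C(C)(C)O[C@@H]2CC[C@]1(C)O[Si](CC)(CC)CC
F6 | step 14 | (1R,2R,3R)-3-ethenyl-4,4-dimethoxy-2-methyl-2-(4-methylpent-3-en-1-yl)cyclohexan-1-ol | O[C@@H]1CCC(OC)(OC)[C@H](C=C)[C@@]1(C)CCC=C(C)C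
F7 | step 14 | (2R,3R,4R)-2-ethenyl-4-hydroxy-3-methyl-3-(4-methylpent-3-en-1-yl)cyclohexan-1-one | O[C@@H]1CCC(=O)[C@H](C=C)[C@@]1(C)CCC=C(C)C
F8 | step 14 | (1S,2R,3R,4R)-2-ethenyl-1,3-dimethyl-3-(4-methylpent-3-en-1-yl)cyclohexane-1,4-diol | O[C@@H]1CC[C@](C)(O)[C@H](C=C)[C@@]1(C)CCC=C(C)C
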